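**Strategy**

Everything rests on cutting the bond between the 3,4-dimethoxyphenyl ring and C4 (furo[3,4-c]furan numbering), the ring B carbon lying between O5 and the hydroxylated ring-fusion carbon C3a. C4 is handled as a latent lactone carbonyl, the anomeric carbon of a C-aryl furanoside. In one flask 3,4-dimethoxyphenyllithium adds to a flat bicyclic α-hydroxy lactone that still carries the ring A aryl enol ether (C1=C6a); acid and silane then reduce both lactol anomers and the enol ether, hydrogen entering three times on the convex face of the cis-fused bicycle. The lone carbinol centre C3a, set by a catalytic asymmetric interrupted Feist–Bénary reaction, thus fixes C4, C1 and C6a with both aryl groups endo.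

Key step: step 4

Remark: locants C1 to C6a in the text are those of the target (C1 aryl carbon of ring A, O2, C3, C3a carbinol ring-fusion carbon, C4 aryl carbon of ring B, O5, C6, C6a); ring A is the O2 ring, ring B the O5 ring; systematic names of intermediates keep their own numbering.

Of the pseudoenantiomeric cinchona catalysts (DHQD)2PYR and (DHQ)2PYR, the one that gives the (4S)-alcohol 3 is used in step 1.

**Route**

Step 1
Reactants: 1 ethyl 3-(3,4-dimethoxyphenyl)-3-oxopropanoate; 2 ethyl 3-bromo-2-oxopropanoate (ethyl bromopyruvate)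
Product: 3 diethyl (4S)-2-(3,4-dimethoxyphenyl)-4-hydroxy-4,5-dihydrofuran-3,4-dicarboxylate
Conditions: (DHQD)2PYR or (DHQ)2PYR (10 mol %, pseudoenantiomer chosen for 4S), 1,8-bis(dimethylamino)naphthalene (1.1 equiv), THF, −78 °C
Reagents that add atoms: none
Why: Interrupted Feist–Bénary reaction: the cinchona base should guide aldol addition of the β-keto ester enolate to the ketone of 2 and so set the tertiary carbinol (later C3a); the enol oxygen then displaces bromide (5-exo-tet) to close ring A, and the ester on the carbinol carbon disfavours dehydration to the furan.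

Step 2
Reactants: 3 diethyl (4S)-2-(3,4-dimethoxyphenyl)-4-hydroxy-4,5-dihydrofuran-3,4-dicarboxylate
Product: 4 (3S)-5-(3,4-dimethoxyphenyl)-4-(ethoxycarbonyl)-3-hydroxy-2,3-dihydrofuran-3-carboxylic acid
Conditions: LiOH·H2O (1.1 equiv), THF–H2O, 0 °C; then 1 M HCl to pH 4
Reagents that add atoms: lithium hydroxide, [Li+].[OH-]
Why: Chemoselective saponification: the α-hydroxy ester is activated by its neighbouring hydroxyl, whereas the other ester is a vinylogous carbonate (β-alkoxyacrylate) deactivated by the ring oxygen; the stereocentre is not touched.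

Step 3
Reactants: 4 (3S)-5-(3,4-dimethoxyphenyl)-4-(ethoxycarbonyl)-3-hydroxy-2,3-dihydrofuran-3-carboxylic acid
Product: 6 (6aS)-4-(3,4-dimethoxyphenyl)-6a-hydroxy-6,6a-dihydro-1H,3H-furo[3,4-c]furan-1-one, via hydroxy acid 5 (not isolated)
Conditions: i-Bu2AlH (5 equiv), CH2Cl2, −78 → −30 °C; aq. potassium sodium tartrate (KNaC4H4O6) work-up at pH 5; crude 5, DCC, DMAP (cat.), CH2Cl2, 0 °C
Reagents that add atoms: none
Why: Diisobutylaluminium hydride should reduce the β-alkoxyacrylate ester to the allylic alcohol while the acid is masked in the flask as its aluminium carboxylate; Steglich lactonisation of the primary alcohol onto the acid then closes ring B, the tertiary alcohol being too hindered to compete.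

Step 4
Reactants: 6 (6aS)-4-(3,4-dimethoxyphenyl)-6a-hydroxy-6,6a-dihydro-1H,3H-furo[3,4-c]furan-1-one; 7 4-bromo-1,2-dimethoxybenzene
Product: 10 (1R,3aS,4S,6aR)-1,4-bis(3,4-dimethoxyphenyl)tetrahydro-1H,3H-furo[3,4-c]furan-3a(4H)-ol (target), via 3,4-dimethoxyphenyllithium 8 (not isolated), via lactol 9 (not isolated)
Conditions: 7 (2.3 equiv), n-BuLi (2.2 equiv), THF, −78 °C; add 6, −78 °C; then CH2Cl2, Et3SiH (8 equiv), CF3CO2H (15 equiv), −78 → −20 °C; aq. NaHCO3
Reagents that add atoms: none
Why: Aryllithium 8 (from bromine–lithium exchange on 7) first deprotonates the tertiary hydroxyl and then adds once to the lactone carbonyl C4, which has no α-hydrogen and gives a lithium lactolate stable at −78 °C, so the aryl–C4 bond should form without enolisation or double addition. Acidification ionises either anomer of lactol 9 to the same aryl-stabilised oxocarbenium ion, and triethylsilane delivers hydride to its convex face, cis to the C3a hydroxyl, so the anomer mixture converges on the one C4 configuration with the aryl group trans to the hydroxyl (endo). In the same medium the acid protonates C6a of the ring A aryl enol ether on the only face that leaves the bicycle cis-fused, and the resulting C1 oxocarbenium ion is likewise reduced from the convex face, which places the second aryl group endo. The closest known reactions are the aryllithium–lactone addition with silane reduction used for 1,2-trans C-aryl glycosides and C-nucleosides, and the ionic hydrogenation of aryl enol ethers; no ring is closed in this step. C4, C1 and C6a are all controlled by the concave shape of the cis-fused 3,7-dioxabicyclo[3.3.0]octane and thus by the single stereocentre C3a. The step needs hydride capture to outrun loss of the C3a hydroxyl (aromatisation of ring A to a furan) and ionisation of the allylic C6–O5 bond; the large excess of silane present before the acid, the low temperature and the electron-poor lactol carbon next to C3a are expected to secure this.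

**Compound list**

1 | ethyl 3-(3,4-dimethoxyphenyl)-3-oxopropanoate | CCOC(=O)CC(=O)c1ccc(OC)c(OC)c1 | starting material
2 | ethyl 3-bromo-2-oxopropanoate | CCOC(=O)C(=O)CBr | starting material
3 | diethyl (4S)-2-(3,4-dimethoxyphenyl)-4-hydroxy-4,5-dihydrofuran-3,4-dicarboxylate | CCOC(=O)C1=C(c2ccc(OC)c(OC)c2)OC[C@]1(O)C(=O)OCC | intermediate
4 | (3S)-5-(3,4-dimethoxyphenyl)-4-(ethoxycarbonyl)-3-hydroxy-2,3-dihydrofuran-3-carboxylic acid | CCOC(=O)C1=C(c2ccc(OC)c(OC)c2)OC[C@]1(O)C(=O)O | intermediate
5 | (3S)-5-(3,4-dimethoxyphenyl)-3-hydroxy-4-(hydroxymethyl)-2,3-dihydrofuran-3-carboxylic acid (not isolated) | OCC1=C(c2ccc(OC)c(OC)c2)OC[C@]1(O)C(=O)O | intermediate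
6 | (6aS)-4-(3,4-dimethoxyphenyl)-6a-hydroxy-6,6a-dihydro-1H,3H-furo[3,4-c]furan-1-one (ring B lactone, ring A enol ether) | COc1ccc(C2=C3COC(=O)[C@@]3(O)CO2)cc1OC | intermediate
7 | 4-bromo-1,2-dimethoxybenzene | Brc1ccc(OC)c(OC)c1 | starting material
8 | 3,4-dimethoxyphenyllithium (not isolated) | [Li]c1ccc(OC)c(OC)c1 | intermediate
9 | (6aS)-1,4-bis(3,4-dimethoxyphenyl)-6,6a-dihydro-1H,3H-furo[3,4-c]furan-1,6a-diol, lactol as both epimers at the lactol carbon (not isolated) | COc1ccc(C2=C3COC(O)(c4ccc(OC)c(OC)c4)[C@@]3(O)CO2)cc1OC | intermediate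
10 | (1R,3aS,4S,6aR)-1,4-bis(3,4-dimethoxyphenyl)tetrahydro-1H,3H-furo[3,4-c]furan-3a(4H)-ol | COc1ccc([C@@H]2OC[C@@]3(O)[C@@H]2CO[C@H]3c2ccc(OC)c(OC)c2)cc1OC | target

**Step count and risks**

Total step count: 4. Longest linear sequence: 4 steps (from 1 or 2).

Steps most likely to fail:

1. Step 4. Under acid the tertiary allylic hydroxyl at C3a may ionise and ring A aromatise to a furan, or the allylic C6–O5 bond may ionise before the enol ether is reduced; the lactolate may also open and take up a second aryllithium. The fallback sets out from 6 and separates the events. Hydroxyl-directed hydrogenation with [Ir(cod)(PCy3)(py)]PF6 and H2 in CH2Cl2 should add hydrogen to the enol ether on the face of the C3a hydroxyl and give (3aR,4R,6aS)-4-(3,4-dimethoxyphenyl)-6a-hydroxytetrahydro-1H,3H-furo[3,4-c]furan-1-one F1, which has no allylic C–O bond left. Aryllithium 8 is then added at −78 °C and the product is isolated as the saturated lactol (3aR,4R,6aS)-1,4-bis(3,4-dimethoxyphenyl)tetrahydro-1H,3H-furo[3,4-c]furan-1,6a-diol F2. Reduction with Et3SiH and BF3·OEt2 in CH2Cl2–MeCN at −40 °C comes back to the route at 10.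

2. Step 1. The acyclic β-keto ester is less acidic than the cyclic diketones for which this catalysis is best established, so an uncatalysed background reaction may erode the enantioselectivity. The fallback sets out from 1 and 2. Pyridine in THF at 0 °C should give racemic diethyl 2-(3,4-dimethoxyphenyl)-4-hydroxy-4,5-dihydrofuran-3,4-dicarboxylate F3. Saponification as in step 2 gives racemic 5-(3,4-dimethoxyphenyl)-4-(ethoxycarbonyl)-3-hydroxy-2,3-dihydrofuran-3-carboxylic acid F4. This is resolved by crystallising the 1-phenylethylammonium salt of the (3S)-acid F5 (the amine used as whichever enantiomer makes this the less soluble salt). Acidification comes back to the route at 4.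

3. Step 3. The aluminium carboxylate may be over-reduced, or the electron-rich hydroxymethyl enol ether may dehydrate during work-up before the lactone closes. The fallback sets out from 2 and changes the group that is reduced. Commercial 3-(3,4-dimethoxyphenyl)-3-oxopropanenitrile (N#CCC(=O)c1ccc(OC)c(OC)c1) under the conditions of step 1 (catalyst of the appropriate handedness) should give ethyl (3S)-4-cyano-5-(3,4-dimethoxyphenyl)-3-hydroxy-2,3-dihydrofuran-3-carboxylate F6. LiOH gives (3S)-4-cyano-5-(3,4-dimethoxyphenyl)-3-hydroxy-2,3-dihydrofuran-3-carboxylic acid F7. i-Bu2AlH at −78 °C stops at the aluminium imine, which cannot be over-reduced, and hydrolysis gives (3S)-5-(3,4-dimethoxyphenyl)-4-formyl-3-hydroxy-2,3-dihydrofuran-3-carboxylic acid F8, a vinylogous formate that is stable to acid. NaBH4 in MeOH at 0 °C reduces only the aldehyde and comes back to the route at 5, which is lactonised to 6 as in step 3.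

Further compounds
F1 | step 4 | (3aR,4R,6aS)-4-(3,4-dimethoxyphenyl)-6a-hydroxytetrahydro-1H,3H-furo[3,4-c]furan-1-one | COc1ccc([C@@H]2OC[C@@]3(O)[C@@H]2COC3=O)cc1OC
F2 | step 4 | (3aR,4R,6aS)-1,4-bis(3,4-dimethoxyphenyl)tetrahydro-1H,3H-furo[3,4-c]furan-1,6a-diol (both epimers at the lactol carbon) | COc1ccc([C@@H]2OC[C@@]3(O)[C@@H]2COC3(O)c2ccc(OC)c(OC)c2)cc1OC
F3 | step 1 | racemic diethyl 2-(3,4-dimethoxyphenyl)-4-hydroxy-4,5-dihydrofuran-3,4-dicarboxylate | CCOC(=O)C1=C(c2ccc(OC)c(OC)c2)OCC1(O)C(=O)OCC
F4 | step 1 | racemic 5-(3,4-dimethoxyphenyl)-4-(ethoxycarbonyl)-3-hydroxy-2,3-dihydrofuran-3-carboxylic acid | CCOC(=O)C1=C(c2ccc(OC)c(OC)c2)OCC1(O)C(=O)O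
F5 | step 1 | 1-phenylethylammonium (3S)-5-(3,4-dimethoxyphenyl)-4-(ethoxycarbonyl)-3-hydroxy-2,3-dihydrofuran-3-carboxylate (hand of the amine not drawn) | CCOC(=O)C1=C(c2ccc(OC)c(OC)c2)OC[C@]1(O)C(=O)[O-].CC([NH3+])c1ccccc1
F6 | step 3 | ethyl (3S)-4-cyano-5-(3,4-dimethoxyphenyl)-3-hydroxy-2,3-dihydrofuran-3-carboxylate | N#CC1=C(c2ccc(OC)c(OC)c2)OC[C@]1(O)C(=O)OCC
F7 | step 3 | (3S)-4-cyano-5-(3,4-dimethoxyphenyl)-3-hydroxy-2,3-dihydrofuran-3-carboxylic acid | N#CC1=C(c2ccc(OC)c(OC)c2)OC[C@]1(O)C(=O)O
F8 | step 3 | (3S)-5-(3,4-dimethoxyphenyl)-4-formyl-3-hydroxy-2,3-dihydrofuran-3-carboxylic acid | O=CC1=C(c2ccc(OC)c(OC)c2)OC[C@]1(O)C(=O)O
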